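Readings and results come from a simulation from invented constants; scatter was added.

| flask | starting material | partner | protic impurity | remark | time |
|---|---|---|---|---|---|
| gamma | 0.20 M | 0.19 M | 0.010 M | run made earlier |  |
| epsilon | 0.20 M | 0.095 M | 0.010 M | run made earlier |  |
| alpha | 0.20 M | 0.14 M | 0.010 M | run made earlier |  |
| spring | 0.20 M | 0.190 M | 0.0100 M | everything together at the start | 3.0 d |
| autumn | 0.20 M (in portions, 3, over 2.5 d) | 0.190 M | 0.0100 M | first portion at the start, last at 2.5 d | 3.0 d |
| midnight | 0.20 M (fed, over 2.5 d) | 0.190 M | 0.0100 M | all else is in the flask from the start; the feed brings no volume worth counting | 3.0 d |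
| winter | 0.20 M | 0.190 M (fed, over 2.5 d) | 0.0100 M | all else is in the flask from the start; the feed brings no volume worth counting | 3.0 d |

| run | time / d | target / % |
|---|---|---|
| gamma | 0.167 | 5 |
| gamma | 0.500 | 24 |
| gamma | 0.833 | 40 |
| gamma | 1.25 | 56 |
| gamma | 1.67 | 59 |
| gamma | 2.50 | 68 |
| gamma | 3.00 | 72 |
| epsilon | 0.500 | 16 |
| epsilon | 1.04 | 30 |
| epsilon | 1.67 | 39 |
| epsilon | 2.08 | 39 |
| epsilon | 2.50 | 42 |
| epsilon | 3.00 | 42 |
| epsilon | 4.00 | 42 |
| alpha | 0.500 | 23 |
| alpha | 1.04 | 42 |
| alpha | 1.67 | 50 |
| alpha | 2.08 | 57 |
| alpha | 2.50 | 57 |
| alpha | 3.00 | 58 |
| alpha | 4.00 | 58 |

(each reading ± 1.5 percentage points)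

- what is said of target includes crystals
- crystals is a solid; its amount is given per volume of the solution
- the earlier runs were read with a standard deviation of 1.5 percentage points
- reactions considered so far: starting material + protic impurity -> quenched substrate; 2 second intermediate -> homo product; partner -> second intermediate; crystals <-> target; open intermediate + second intermediate -> target; starting material -> open intermediate

- the flask with the highest amount of target, in percent of the starting material charged ("all alike" if they lie within 1.5 percentage points) (spring / autumn / midnight / winter / all alike)
- final target, as a percentage of the starting material charged, in spring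
- final target, as a percentage of the starting material charged, in autumn
- final target, as a percentage of the starting material charged, in midnight
- final target, as a percentage of the starting material charged, in winter

- Partner could not vanish: each unit I charged ended as target, stayed as partner or second intermediate, or went, two at a time, into homo product. So where partner was the limiting reagent, the charge minus the target plateau showed the loss.
- The epsilon plateau showed a loss of 0.0110 M and the alpha plateau 0.0240 M. The charge had grown by a factor of 1.47 and the loss by 2.18, so the loss went roughly with the square of the charge.
- For partner and starting material both in from the start, I froze that as the homo tax, the partner lost per square of c(partner) charged: 1.22 M⁻¹ from epsilon and 1.22 M⁻¹ from alpha. Both rest on plateaus read with a scatter of 1.5 percentage points.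
- The tail after feeding ran 0.500 d. Epsilon's first reading, taken as a first-order rise towards its plateau, gave a rise time to half that plateau of about 0.723 d, longer than the tail, so I expected material fed last to be unfinished at the end.
- Then came the feed, 2.5 d, which spanned about 3.46 rise times, and the whole run, 3.0 d, by which the epsilon and alpha readings had levelled.
- My reckoning put the spring plateau at 73.0 %. The tax was read with starting material in from the start, so I took no number from it for autumn or midnight.
- The forecast chose winter, with 72 % for spring, 50 % for autumn, 49 % for midnight and 75 % for winter. Its words on delay were that it “leaves second intermediate waiting”.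
- The flasks gave 70.8 % in spring, 37.1 % in autumn, 32.1 % in midnight and 75.6 % in winter, so winter stood highest.

    starting material + protic impurity → quenched substrate (k = 0.0414 M⁻¹ min⁻¹)
    2 second intermediate → homo product (k = 0.0575 M⁻¹ min⁻¹)
    partner → second intermediate (k = 9.73 × 10⁻⁴ min⁻¹)
    crystals ⇌ target, rate k4*(cs4 - [target]) while solid is left; crystals form when [target] > cs4 (solubility = 0.180 M, k = 0.0881 min⁻¹)
    open intermediate + second intermediate → target (k = 0.136 M⁻¹ min⁻¹)
    starting material → open intermediate (k = 8.44 × 10⁻⁴ min⁻¹)

- After 3.00 d, spring's homo product held 0.0450 M of partner, close to the tax of 0.0440 M, while midnight's held 0.123 M, more than that tax. Taking the path to homo product away shrank the gap between winter and midnight from 43 points to 3.1 points.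
- For winter left until 5.0 d, I treated the partner feed as about 3.46 slices of one rise time each. Taxing each slice by its square estimated a loss of 0.0127 M and a plateau near 88.6 %; in that computed flask, homo product held 0.0108 M of partner and target stood at 88.2 %, with 6.60 % still as open intermediate.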